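East loses starting complex faster than south-west over the first 40.0 min, 12.0% against 9.00%.

| flask | starting complex | incoming ligand | protic impurity | remark | time |
|---|---|---|---|---|---|
| east | 36 mM | 0.50 equiv | 0.48 mM | run made earlier |  |
| south-west | 24 mM | 0.50 equiv | 0.24 mM | run made earlier |  |
| beta | 24 mM | 0.500 equiv | 0.480 mM |  | 5.0 h |
| gamma | 24 mM | 0.800 equiv | 0.480 mM |  | 5.0 h |
| epsilon | 24 mM | 4.00 equiv | 0.480 mM |  | 5.0 h |

| run | time / min | complex with two exchanged / % | complex with one exchanged / % | starting complex / % |
|---|---|---|---|---|
| east | 8.00 | 0 | 1 | 96 |
| east | 20.0 | 0 | 5 | 92 |
| east | 40.0 | 3 | 13 | 88 |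
| east | 60.0 | 4 | 12 | 89 |
| east | 80.0 | 3 | 14 | 85 |
| east | 120 | 0 | 15 | 80 |
| south-west | 8.00 | 0 | 0 | 96 |
| south-west | 15.0 | 0 | 6 | 97 |
| south-west | 25.0 | 1 | 9 | 94 |
| south-west | 40.0 | 0 | 4 | 91 |
| south-west | 60.0 | 1 | 9 | 88 |
| south-west | 120 | 0 | 17 | 80 |

(readings scatter by 2 percentage points)

1. which of these holds the largest part of the starting complex at the end of beta (starting complex / complex with one exchanged / complex with two exchanged)
2. which of these holds the largest part of the starting complex at the end of gamma (starting complex / complex with one exchanged / complex with two exchanged)
3. which of these holds the largest part of the starting complex at the end of epsilon (starting complex / complex with one exchanged / complex with two exchanged)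
4. how much complex with two exchanged is there at the end of gamma, in percent of the starting complex charged

Column against column, the charged ligand concentration X is 18.0 mM in east and 12.0 mM in south-west, a ratio of 1.50. The losses at that row stand at 1.33, so the reading is a rate first order in ligand, though the readings scatter by 2 percentage points. The last rows tie at 80% and 80%, which stands against this reading. By then at least 40.0% of each ligand charge is spent, so the early row is the one that shows X as charged.

That row gives 0.178 L mol⁻¹ min⁻¹ from east and 0.196 L mol⁻¹ min⁻¹ from south-west. Their mean is the rate constant per unit of ligand, k = 0.187 L mol⁻¹ min⁻¹. The exposure E = k·X·t then counts e-foldings of the forward step at charged ligand, with k·X as a pseudo-first-order constant.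

Beta has E = 0.673, and its ligand charge holds starting complex at or above 50.0%, so starting complex stays largest. Gamma has E = 1.08. Ligand falls there; taken one for one with the starting complex used, the integrated second-order law with k leaves starting complex at 51.4%, more than the 48.6% open to the other forms together, so this reckoning keeps it largest. Epsilon has E = 5.39, and its ligand exceeds the two equivalents a double exchange takes. This reckoning therefore puts starting complex out of first place there, but E counts the first exchange, so it does not choose between complex with one exchanged and complex with two exchanged. For gamma's complex with two exchanged the readings yield no constant, since their highest value, 4% in east, lies two standard deviations from zero.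

The forecast, reading a “first-order, dissociative loss”, gave starting complex as largest in epsilon, as in beta and gamma, and 6% for gamma's complex with two exchanged, so it parts from this reckoning at epsilon.

    starting complex + incoming ligand ⇌ leaving ligand + complex with one exchanged (K = 0.870, k = 0.00310 L mol⁻¹ s⁻¹)
    complex with one exchanged + incoming ligand ⇌ leaving ligand + complex with two exchanged (K = 2.70, k = 0.00120 L mol⁻¹ s⁻¹)
    complex with one exchanged → over-reaction product (k = 4.40 × 10⁻⁷ s⁻¹)
    complex with one exchanged ⇌ isomer of the product (K = 0.680, k = 4.50 × 10⁻⁵ s⁻¹)
    protic impurity + incoming ligand → quenched reagent (k = 0.700 L mol⁻¹ s⁻¹)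

Gamma ends with 4.48% of complex with two exchanged. Epsilon ends with complex with two exchanged largest, and its starting complex stands at 15.4%, far above the 0.458% of the forward step, beside 31.3 mM of leaving ligand. A neighbour of gamma charged with 3.20 equiv of incoming ligand has E = 4.31, above gamma's, and it ends with complex with two exchanged largest at 36.4%.

(The runs were generated by integration for an exercise; scatter was added.)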